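## Structural features

Locants: benzofuran numbering for rings A and B, primed locants for the pyranone (ring C), double-primed locants for the C8 chain (C1'' is bonded to C2).

- Ring A is a fully substituted phloroglucinol nucleus. It is fused through C3a and C7a to a 2,3-dihydrofuran (ring B) and joined through a CH2 group on C7 to C3' of a 6-ethyl-4-hydroxy-5-methyl-2-pyranone (ring C).
- Ring A also carries an acetyl group at C5 between the two hydrogen-bonded phenols at C4 and C6, so each of its six carbons bears a different substituent.
- The only stereocentre is C2 (R). It carries the ring oxygen and the 6-methylhepta-1,5-dien-2-yl chain and has no stereogenic neighbour, so nothing in the molecule can relay its configuration.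
- Fragile elements are:
  - the allylic aryl ether C2–O1, which can be ionised by acid or by zerovalent palladium;
  - the 1,1-disubstituted and trisubstituted alkenes, which are acid-labile;
  - the C7 benzylic carbon, which is flanked by three oxygen-bearing ring carbons and ionises easily;
  - the free acylphloroglucinol and the base-sensitive pyranone.
- The real difficulty is twofold: the substitution pattern of ring A must be fixed without ambiguity, and the isolated C2 centre must be set in the absolute sense.
- The key step uses the O1–C2–C3 unit of ring B. It is a 1,2-oxygenated two-carbon fragment that maps onto a terminal epoxide whose stereocentre becomes C2. C3 bonds to the C–H carbon C3a and O1 to the iodine-bearing carbon C7a of an iodoarene whose second ortho position is already the future C7.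

## Logic of the disconnections

**24 to 18 and 22.** The bond between the bridging CH2 and C3' is cut, together with the O–CH2 bonds of two phenol acetals. The CH2 on C7 lies ortho to two oxygen-bearing carbons and para to a third, so its oxygen derivative ionises readily, and C3' of 22 is the nucleophilic carbon of a vinylogous acid. The cut removes ring C in one stroke and leaves 18, which is fully protected and base-stable. The forward step must unmask two phenols, ionise the benzylic acetal and form the C–C bond under acid mild enough to spare the diene and the allylic ether at C2.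

**22 to 21 to 19.** Ring C is opened at O1'–C2' to 21, and 21 is cut at C4–C5 into 19 and an activated propanoyl donor. Both bonds are those of a polyketide-type assembly, and the symmetry of the donor leaves no regiochemical question. The forward demand is γ-selective acylation of the dianion 20 without proton transfer to the product.

**18 to 16.** The C5–acetyl bond is cut. C5–H is the only ring hydrogen and lies between two acetal oxygens, so it is the natural site of directed metalation through 17. Introducing the ketone after the methylenation avoids having two carbonyl groups compete for the methylene-transfer reagent. The demand is that deprotonation at C5 outruns deprotonation at the benzylic CH2 and at C3.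

**16 to 15 to 14 to 13.** The C1''=CH2 bond is cut to the ketone 15, which is traced back to the alcohol 14 and its silyl ether 13. The alkene cannot be present earlier, because an alkenyl epoxide would be ionised by zerovalent palladium. C2 becomes α to a carbonyl group in 15, so oxidation and methylenation must both be non-enolising.

**13 to 6 and 12 (key disconnection).** C3–C3a and C7a–O1 are cut. This removes ring B, takes the only stereocentre out of the aromatic half and places it in the small epoxide 12, and leaves 6, in which iodine marks C7a and the CH2O group marks C7.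
- The forward step needs palladation of a C–H bond flanked by an acetal oxygen, attack at the terminal epoxide carbon, and ring closure through the C2 oxygen only.
- The oxygen on C1'' is therefore carried as a triisopropylsilyl ether rather than a smaller silyl ether. A smaller group could migrate to the neighbouring alkoxide formed in this step and divert closure to a six-membered chroman.

**12 to 11 to 10 to 7 and 8.** The O–Si bond, then the epoxide C–O bonds, then the C3–C4 bond of 10 are cut. The carbinol centre of 10 is used only as the handle for a kinetic resolution that sets the epoxide carbon, and it is erased at 15. The demand is a high selectivity factor in the resolution, and the remote trisubstituted alkene must stay untouched.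

**6 to 5 to 4 to 3 to 2 to 1.** The benzylic acetal, the C7 oxidation level, the phenol acetals, the methyl ethers and finally the C7–CHO bond are removed. Formylation of 1 next to iodine fixes the 1,2,3,5 pattern of 6 at the outset. The methyl ethers are exchanged early for acetals that can be removed at the end beside the diene.

## Other disconnections considered

**Alternative 1:**
- **Cut and key step.** The cut is C5–C6 inside ring A, after ring A has been traced back to a polyketide chain. The precursor is the methylene-bridged bis-pyranone A2, whose 6-acetonyl pyranone half holds all six ring A carbons and the acetyl group. Mg(OMe)2 in methanol would open that lactone to a chelated triketo ester. The carbanion between the two distal carbonyls would attack the ester (Claisen condensation), and aromatisation would give the acetylphloroglucinol–pyranone A1.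
- **In favour.** Ring A would be created with the acetyl and pyranylmethyl groups already in the correct relationship, without protecting groups, and the CH2 bridge would be made at the easy bis-pyranone stage.
- **Against.** A1 contains nothing of ring B. C2, C3 and the whole C8 chain would have to be attached to the one free ring carbon of an unprotected polyphenol. Ring closure would have to choose the C7a oxygen over the C4 oxygen, both of which flank that carbon. C2 would have to be set by a reagent-controlled oxidation that must also tell two trisubstituted alkenes apart. An aldol mode of cyclisation and methanolysis of the second pyranone could compete with the Claisen mode.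
- **Comparison.** On structure it is the better plan for ring A and the bridge, and the weaker one for the placement of ring B and for C2. On mechanism it is metal-free ionic condensation chemistry, equal in convergence and easier to scale than the chosen plan. On step economy it is shorter up to A1, which is a point in its favour, but the open end-game would make the whole longer and less certain.

**Alternative 2:**
- **Cut and key step.** The cuts are C2–C3 and O1–C2. C2 and the side-chain ketone come from the sulfonium ylide A5, and C3 from the benzylic carbon of the sulfone A4. Base would expel sulfinate from A4 to give an ortho-quinone methide, A5 would add to its methylene carbon, and the C7a phenoxide would displace the sulfonium group in a 5-exo-tet closure under a chiral hydrogen-bond donor to give the ketone A3.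
- **In favour.** A3 already has C1'' at the ketone level and the acetyl group in place, so desilylation, oxidation and the lithiation step of the chosen route disappear. No transition metal and no resolution are needed.
- **Against.** The methide carbon is unsubstituted, so the addition creates no stereocentre. C2 is fixed only in the ring-closing displacement at a carbon α to both a ketone and a sulfonium group, which epimerises freely, and A3 remains an enolisable α-aryloxy ketone under the basic conditions. A3 also lacks the C7 carbon, which would have to be added after deprotection by a three-component coupling with 22 and a one-carbon electrophile. The methylenation would have to distinguish two ketones.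
- **Comparison.** On structure both plans fix the ring A pattern through the precursor, and the late C7 functionalisation, which avoids a benzylic acetal, is the equal or the better of the chosen plan. On mechanism the configuration would rest on catalyst control of a very simple substrate pair, whereas the chosen plan carries C2 intact from 12. On step economy this alternative is the better one as far as the ketone stage, provided the enantioselectivity holds.

**Alternative 3:**
- **Cut and key step.** The cuts are C4'–C5' and O1'–C2' of ring C, which would be built last on a finished ring A/ring B core. In that core C7–CH2 and the C6 oxygen are tied into a six-membered aryl lactone, the acid chloride A7. A7 would C-acylate the silyl enol ether A8, and the enol oxygen of the new 1,3-diketone would attack the aryl lactone carbonyl. Transacylation would close the pyranone and free the C6 phenol, giving the acetate A6. Mild solvolysis of the acetate would complete the synthesis.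
- **In favour.** The CH2 bridge is made early by carbonyl chemistry and not by a late cation. The aryl ester is an internal activated acyl donor, so ring C closes intramolecularly. The symmetrical ketone behind A8 leaves no regiochemical doubt.
- **Against.** A7 is a malonic half-ester chloride with an acidic α-hydrogen and is prone to ketene formation. Making it exposes the diene and the allylic aryl ether to a chlorinating agent and HCl. C4–OH needs an acetate that must later be removed beside a base-sensitive pyranone. Ring C is built in several linear steps on the most valuable intermediate. The plan also does not address ring B or C2 and would still need the chosen key step or an equivalent.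
- **Comparison.** On structure it is complementary (it solves ring C, not ring B). On mechanism the joining step avoids acid and a benzylic cation, which is a point where it is the better plan. On step economy it is longer and less convergent.

Key step: step 9

Assumption: the C1'' carbinol centre of 11 to 14 is transient (erased in step 11), so only the epoxide carbon of 11 has to be controlled; it must be R to give (2R)-24.

Step 1
Reactants: 1 1-iodo-3,5-dimethoxybenzene
Product: 2 2-iodo-4,6-dimethoxybenzaldehyde
Conditions: POCl3, DMF, 0 → 90 °C; then H2O, 0 °C
Reagents that add atoms: N,N-dimethylformamide, CN(C)C=O; water, O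
Why: Vilsmeier–Haack formylation; the chloroiminium ion should attack the carbon next to iodine, which is para to one methoxy group and ortho to the other, rather than the more hindered carbon between the two methoxy groups. Any 4-iodo-2,6-dimethoxy isomer would be removed by crystallisation.

Step 2
Reactants: 2 2-iodo-4,6-dimethoxybenzaldehyde
Product: 3 2,4-dihydroxy-6-iodobenzaldehyde
Conditions: BBr3, CH2Cl2, −78 °C → rt; then H2O
Reagents that add atoms: none
Why: Lewis-acid cleavage of both aryl methyl ethers; the aldehyde and the carbon–iodine bond are inert to BBr3. The methyl groups must go here because they could not be removed at the end beside the diene.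

Step 3
Reactants: 3 2,4-dihydroxy-6-iodobenzaldehyde
Product: 4 2-iodo-4,6-bis(methoxymethoxy)benzaldehyde
Conditions: NaH, MOMCl, DMF, 0 °C → rt
Reagents that add atoms: chloromethyl methyl ether, COCCl
Why: Williamson-type acetal formation on both phenoxides; NaH is used so that the hydroxyl hydrogen-bonded to the aldehyde is alkylated as well.

Step 4
Reactants: 4 2-iodo-4,6-bis(methoxymethoxy)benzaldehyde
Product: 5 [2-iodo-4,6-bis(methoxymethoxy)phenyl]methanol
Conditions: NaBH4, THF/MeOH, 0 °C
Reagents that add atoms: none
Why: Borohydride reduction of the aldehyde; it is run after phenol protection so that no free ortho- or para-hydroxybenzyl alcohol, which would lose water to a quinone methide, is ever present.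

Step 5
Reactants: 5 [2-iodo-4,6-bis(methoxymethoxy)phenyl]methanol
Product: 6 1-iodo-3,5-bis(methoxymethoxy)-2-[(methoxymethoxy)methyl]benzene
Conditions: MOMCl, iPr2NEt, CH2Cl2, 0 °C → rt
Reagents that add atoms: chloromethyl methyl ether, COCCl
Why: Acetalisation of the primary alcohol; the benzylic MOM ether is stable to base, organolithium and palladium chemistry and is the latent leaving group of step 16.

Step 6
Reactants: 7 5-bromo-2-methylpent-2-ene; 8 acrolein
Product: 10 rac-7-methylocta-1,6-dien-3-ol, via (4-methylpent-3-en-1-yl)magnesium bromide 9 (not isolated)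
Conditions: Mg, I2 (cat.), THF, rt → 40 °C; then 8, −78 → 0 °C; sat. aq NH4Cl
Reagents that add atoms: none
Why: Grignard formation and 1,2-addition to the enal at low temperature; the product is racemic by design because the carbinol centre serves only as the handle for the resolution in step 7.

Step 7
Reactants: 10 rac-7-methylocta-1,6-dien-3-ol
Product: 11 (1S)-5-methyl-1-[(2R)-oxiran-2-yl]hex-4-en-1-ol
Conditions: Ti(OiPr)4 (15 mol %), L-(+)-DIPT (20 mol %), TBHP (0.45 equiv), 4 Å MS, CH2Cl2, −20 °C
Reagents that add atoms: tert-butyl hydroperoxide, CC(C)(C)OO
Why: Sharpless asymmetric epoxidation in its kinetic-resolution mode; with the L-(+)-tartrate the (S)-alcohol should react fast and receive oxygen on the vinyl face anti to the carbinol substituent (erythro), which makes the epoxide carbon R, while the (R)-alcohol is left behind and separated. The remote trisubstituted alkene is not allylic to the hydroxyl group and should not be touched by the titanium peroxide at −20 °C.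

Step 8
Reactants: 11 (1S)-5-methyl-1-[(2R)-oxiran-2-yl]hex-4-en-1-ol
Product: 12 (2R)-2-[(1S)-5-methyl-1-{[tri(propan-2-yl)silyl]oxy}hex-4-en-1-yl]oxirane
Conditions: TIPSOTf, 2,6-lutidine, CH2Cl2, −78 → 0 °C
Reagents that add atoms: triisopropylsilyl trifluoromethanesulfonate, CC(C)[Si](C(C)C)(C(C)C)OS(=O)(=O)C(F)(F)F
Why: Silylation of the secondary alcohol, which blocks Payne rearrangement under the basic conditions of step 9; the triisopropylsilyl group is chosen because it resists 1,2-migration from oxygen to the neighbouring alkoxide generated in that step.

Step 9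
Reactants: 6 1-iodo-3,5-bis(methoxymethoxy)-2-[(methoxymethoxy)methyl]benzene; 12 (2R)-2-[(1S)-5-methyl-1-{[tri(propan-2-yl)silyl]oxy}hex-4-en-1-yl]oxirane
Product: 13 (2R)-4,6-bis(methoxymethoxy)-7-[(methoxymethoxy)methyl]-2-[(1S)-5-methyl-1-{[tri(propan-2-yl)silyl]oxy}hex-4-en-1-yl]-2,3-dihydro-1-benzofuran
Conditions: Pd(OAc)2 (10 mol %), XPhos (20 mol %), potassium 5-norbornene-2-carboxylate (50 mol %), K2CO3 (2 equiv), 12 (1.5 equiv), NMP, 80 °C
Reagents that add atoms: none
Why: Palladium/norbornene (Catellani-type) annulation of an aryl iodide with a terminal epoxide to a 2,3-dihydrobenzofuran, a known reaction class: zerovalent palladium inserts into the carbon–iodine bond at C7a, the norbornene inserts, and carboxylate-assisted palladation of the only free ortho C–H (C3a) gives the aryl–norbornyl palladacycle of divalent palladium. The palladacycle should open 12 at its unsubstituted CH2 carbon in an SN2-type oxidative addition to tetravalent palladium, and reductive elimination then forms C3–C3a. With both ortho positions occupied, β-carbon elimination expels norbornene and leaves an aryl–palladium alkoxide, which closes ring B by C7a–O1 reductive elimination from a six-membered oxapalladacycle, the oxygen being the former epoxide oxygen. No stereocentre is created: C2 keeps the R configuration of 12 because none of its bonds is broken, and C1'' is a spectator. The step needs attack at the terminal epoxide carbon (secured by sterics), alkylation at C3a alone (C7 is blocked by its CH2OMOM group, which also forces norbornene extrusion), and closure through the C2 oxygen alone (secured by the non-migrating triisopropylsilyl group, which keeps the six-membered chroman pathway closed). The bulky biaryl phosphine should favour C–O reductive elimination over β-hydride loss from the secondary alkoxide, and the trisubstituted alkene is too hindered to compete with norbornene for the aryl–palladium species.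

Step 10
Reactants: 13 (2R)-4,6-bis(methoxymethoxy)-7-[(methoxymethoxy)methyl]-2-[(1S)-5-methyl-1-{[tri(propan-2-yl)silyl]oxy}hex-4-en-1-yl]-2,3-dihydro-1-benzofuran
Product: 14 (1S)-1-[(2R)-4,6-bis(methoxymethoxy)-7-[(methoxymethoxy)methyl]-2,3-dihydro-1-benzofuran-2-yl]-5-methylhex-4-en-1-ol
Conditions: TBAF, THF, 0 °C → rt
Reagents that add atoms: none
Why: Fluoride cleavage of the silyl ether; MOM acetals, aryl ethers and the alkene are inert to fluoride.

Step 11
Reactants: 14 (1S)-1-[(2R)-4,6-bis(methoxymethoxy)-7-[(methoxymethoxy)methyl]-2,3-dihydro-1-benzofuran-2-yl]-5-methylhex-4-en-1-ol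
Product: 15 1-[(2R)-4,6-bis(methoxymethoxy)-7-[(methoxymethoxy)methyl]-2,3-dihydro-1-benzofuran-2-yl]-5-methylhex-4-en-1-one
Conditions: Dess–Martin periodinane, NaHCO3, CH2Cl2, 0 °C → rt
Reagents that add atoms: none
Why: Dess–Martin oxidation under buffered, non-enolising conditions, so the α-aryloxy centre C2 should keep its configuration; the C1'' stereocentre is erased here.

Step 12
Reactants: 15 1-[(2R)-4,6-bis(methoxymethoxy)-7-[(methoxymethoxy)methyl]-2,3-dihydro-1-benzofuran-2-yl]-5-methylhex-4-en-1-one
Product: 16 (2R)-4,6-bis(methoxymethoxy)-7-[(methoxymethoxy)methyl]-2-(6-methylhepta-1,5-dien-2-yl)-2,3-dihydro-1-benzofuran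
Conditions: Cp2Ti(μ-Cl)(μ-CH2)AlMe2 (1.5 equiv), pyridine, THF/toluene, −40 → 0 °C; then 0.1 M aq NaOH
Reagents that add atoms: Cp2Ti(μ-Cl)(μ-CH2)AlMe2, C[Al-]1(C)C[Ti](C2C=CC=C2)(C2C=CC=C2)[Cl+]1
Why: Tebbe methylenation through Cp2Ti=CH2 and an oxatitanacyclobutane; the reagent is not basic, so the ketone next to the enolisable C2–H should be converted without loss of configuration. Acetals, aryl ethers and the trisubstituted alkene are inert.

Step 13
Reactants: 16 (2R)-4,6-bis(methoxymethoxy)-7-[(methoxymethoxy)methyl]-2-(6-methylhepta-1,5-dien-2-yl)-2,3-dihydro-1-benzofuran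
Product: 18 1-[(2R)-4,6-bis(methoxymethoxy)-7-[(methoxymethoxy)methyl]-2-(6-methylhepta-1,5-dien-2-yl)-2,3-dihydro-1-benzofuran-5-yl]ethan-1-one, via C5 aryllithium 17 (not isolated)
Conditions: n-BuLi, TMEDA, THF, −78 → −20 °C; then N-methoxy-N-methylacetamide, −78 °C → rt; H2O
Reagents that add atoms: N-methoxy-N-methylacetamide, CC(=O)N(C)OC
Why: Directed ortho-metalation followed by Weinreb ketone synthesis; C5–H lies between two MOM ethers and is the most acidic and best-coordinated site. The amide gives a stable chelate that releases the methyl ketone only on quench, so no tertiary alcohol should form.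

Step 14
Reactants: 19 methyl 3-oxopentanoate
Product: 21 methyl 4-methyl-3,5-dioxoheptanoate, via dilithium dienolate 20 (not isolated)
Conditions: LiN(iPr)2 (2.2 equiv), THF, −78 → 0 °C; then N-methoxy-N-methylpropanamide, −78 → 0 °C; 1 M HCl
Reagents that add atoms: N-methoxy-N-methylpropanamide, CCC(=O)N(C)OC
Why: β-Keto ester dianion acylation; the dianion reacts at its more basic γ-carbon (C4). The tetrahedral chelate from the Weinreb amide survives until work-up, which prevents proton transfer to the product and double acylation.

Step 15
Reactants: 21 methyl 4-methyl-3,5-dioxoheptanoate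
Product: 22 6-ethyl-4-hydroxy-5-methyl-2H-pyran-2-one
Conditions: DBU (1.1 equiv), toluene, 110 °C; then 1 M HCl
Reagents that add atoms: none
Why: Base-induced lactonisation of a 3,5-dioxo ester: the C5 enol oxygen attacks the ester carbonyl (6-exo-trig) and enolisation gives the 4-hydroxy-2-pyranone. Loss of methanol and the stability of the pyranone drive the reaction.

Step 16
Reactants: 18 1-[(2R)-4,6-bis(methoxymethoxy)-7-[(methoxymethoxy)methyl]-2-(6-methylhepta-1,5-dien-2-yl)-2,3-dihydro-1-benzofuran-5-yl]ethan-1-one; 22 6-ethyl-4-hydroxy-5-methyl-2H-pyran-2-one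
Product: 24 3-{[(2R)-5-acetyl-4,6-dihydroxy-2-(6-methylhepta-1,5-dien-2-yl)-2,3-dihydro-1-benzofuran-7-yl]methyl}-6-ethyl-4-hydroxy-5-methyl-2H-pyran-2-one, via ortho-quinone methide 23 (not isolated)
Conditions: HCl (0.2 M), 22 (3 equiv), MeOH, 0 °C → rt
Reagents that add atoms: none
Why: Acid-catalysed acetal cleavage coupled to an ortho-quinone methide (Friedel–Crafts-type) alkylation of a 4-hydroxy-2-pyranone: the phenolic MOM groups are solvolysed, and the benzylic acetal at C7 ionises because the cation is stabilised by the oxygens on C6 and C7a (ortho) and C4 (para) and collapses to 23. The enol of 22, present in excess, should add through C3' and restore the aromatic ring A. Methanol holds the released one-carbon units as dimethoxymethane and captures the cation only reversibly, so the C–C adduct should accumulate; C2 is not involved.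

Compound list

1 | 1-iodo-3,5-dimethoxybenzene | COc1cc(I)cc(OC)c1 | starting material
2 | 2-iodo-4,6-dimethoxybenzaldehyde | O=Cc1c(I)cc(OC)cc1OC | intermediate
3 | 2,4-dihydroxy-6-iodobenzaldehyde | O=Cc1c(I)cc(O)cc1O | intermediate
4 | 2-iodo-4,6-bis(methoxymethoxy)benzaldehyde | O=Cc1c(I)cc(OCOC)cc1OCOC | intermediate
5 | [2-iodo-4,6-bis(methoxymethoxy)phenyl]methanol | OCc1c(I)cc(OCOC)cc1OCOC | intermediate
6 | 1-iodo-3,5-bis(methoxymethoxy)-2-[(methoxymethoxy)methyl]benzene | COCOCc1c(I)cc(OCOC)cc1OCOC | intermediate
7 | 5-bromo-2-methylpent-2-ene | CC(C)=CCCBr | starting material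
8 | acrolein | C=CC=O | starting material
9 | (4-methylpent-3-en-1-yl)magnesium bromide | CC(C)=CCC[Mg]Br | intermediate (not isolated)
10 | rac-7-methylocta-1,6-dien-3-ol | CC(C)=CCCC(O)C=C | intermediate
11 | (1S)-5-methyl-1-[(2R)-oxiran-2-yl]hex-4-en-1-ol | CC(C)=CCC[C@H](O)[C@H]1CO1 | intermediate
12 | (2R)-2-[(1S)-5-methyl-1-{[tri(propan-2-yl)silyl]oxy}hex-4-en-1-yl]oxirane | CC(C)=CCC[C@H](O[Si](C(C)C)(C(C)C)C(C)C)[C@H]1CO1 | intermediate
13 | (2R)-4,6-bis(methoxymethoxy)-7-[(methoxymethoxy)methyl]-2-[(1S)-5-methyl-1-{[tri(propan-2-yl)silyl]oxy}hex-4-en-1-yl]-2,3-dihydro-1-benzofuran | CC(C)=CCC[C@H](O[Si](C(C)C)(C(C)C)C(C)C)[C@H]1Cc2c(OCOC)cc(OCOC)c(COCOC)c2O1 | intermediate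
14 | (1S)-1-[(2R)-4,6-bis(methoxymethoxy)-7-[(methoxymethoxy)methyl]-2,3-dihydro-1-benzofuran-2-yl]-5-methylhex-4-en-1-ol | CC(C)=CCC[C@H](O)[C@H]1Cc2c(OCOC)cc(OCOC)c(COCOC)c2O1 | intermediate
15 | 1-[(2R)-4,6-bis(methoxymethoxy)-7-[(methoxymethoxy)methyl]-2,3-dihydro-1-benzofuran-2-yl]-5-methylhex-4-en-1-one | CC(C)=CCCC(=O)[C@H]1Cc2c(OCOC)cc(OCOC)c(COCOC)c2O1 | intermediate
16 | (2R)-4,6-bis(methoxymethoxy)-7-[(methoxymethoxy)methyl]-2-(6-methylhepta-1,5-dien-2-yl)-2,3-dihydro-1-benzofuran | C=C(CCC=C(C)C)[C@H]1Cc2c(OCOC)cc(OCOC)c(COCOC)c2O1 | intermediate
17 | [(2R)-4,6-bis(methoxymethoxy)-7-[(methoxymethoxy)methyl]-2-(6-methylhepta-1,5-dien-2-yl)-2,3-dihydro-1-benzofuran-5-yl]lithium | C=C(CCC=C(C)C)[C@H]1Cc2c(OCOC)c([Li])c(OCOC)c(COCOC)c2O1 | intermediate (not isolated)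
18 | 1-[(2R)-4,6-bis(methoxymethoxy)-7-[(methoxymethoxy)methyl]-2-(6-methylhepta-1,5-dien-2-yl)-2,3-dihydro-1-benzofuran-5-yl]ethan-1-one | C=C(CCC=C(C)C)[C@H]1Cc2c(OCOC)c(C(C)=O)c(OCOC)c(COCOC)c2O1 | intermediate
19 | methyl 3-oxopentanoate | CCC(=O)CC(=O)OC | starting material
20 | dilithium 1-methoxypenta-1,3-diene-1,3-bis(olate) (dianion of 19) | [Li+].[Li+].CC=C([O-])C=C([O-])OC | intermediate (not isolated)
21 | methyl 4-methyl-3,5-dioxoheptanoate | CCC(=O)C(C)C(=O)CC(=O)OC | intermediate
22 | 6-ethyl-4-hydroxy-5-methyl-2H-pyran-2-one | CCc1oc(=O)cc(O)c1C | intermediate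
23 | (2R)-5-acetyl-4-hydroxy-7-methylidene-2-(6-methylhepta-1,5-dien-2-yl)-2,3-dihydro-1-benzofuran-6(7H)-one | C=C(CCC=C(C)C)[C@H]1CC2=C(O1)C(=C)C(=O)C(C(C)=O)=C2O | intermediate (not isolated)
24 | 3-{[(2R)-5-acetyl-4,6-dihydroxy-2-(6-methylhepta-1,5-dien-2-yl)-2,3-dihydro-1-benzofuran-7-yl]methyl}-6-ethyl-4-hydroxy-5-methyl-2H-pyran-2-one | C=C(CCC=C(C)C)[C@H]1Cc2c(O)c(C(C)=O)c(O)c(Cc3c(O)c(C)c(CC)oc3=O)c2O1 | target

Total step count: 16. Longest linear sequence: 11 steps (steps 1 to 5, 9 to 13 and 16).

Steps least certain to work

**Step 9 (key step).**
- What may go wrong: palladation of the C3a–H bond may be slow because it is flanked by the C4 acetal oxygen. The aryl–palladium species would then be consumed by reduction or by norbornene-containing side products before alkylation. Halide-induced rearrangement of the epoxide would add to the loss.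
- Fallback: it replaces C–H activation by a pre-installed halogen, sets out from 12 and rejoins the route at 13.
  - 1-Bromo-3,5-dimethoxybenzene F1 would be formylated as in step 1 to 2-bromo-4,6-dimethoxybenzaldehyde F2.
  - F2 would be iodinated (NIS, TFA cat., MeCN) at the carbon between bromine and methoxy, which is para to the other methoxy group, to give 2-bromo-3-iodo-4,6-dimethoxybenzaldehyde F3.
  - The operations of steps 2 to 5 would then lead through 2-bromo-4,6-dihydroxy-3-iodobenzaldehyde F4, 2-bromo-3-iodo-4,6-bis(methoxymethoxy)benzaldehyde F5 and [2-bromo-3-iodo-4,6-bis(methoxymethoxy)phenyl]methanol F6 to 3-bromo-2-iodo-1,5-bis(methoxymethoxy)-4-[(methoxymethoxy)methyl]benzene F7.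
  - Selective iodine–magnesium exchange (iPrMgCl·LiCl, THF, −40 °C) and CuI-catalysed opening of 12 at its terminal carbon would give (2R,3S)-1-{2-bromo-4,6-bis(methoxymethoxy)-3-[(methoxymethoxy)methyl]phenyl}-7-methyl-3-{[tri(propan-2-yl)silyl]oxy}oct-6-en-2-ol F8.
  - Intramolecular palladium-catalysed aryl ether formation (Pd(OAc)2, a bulky biaryl phosphine, Cs2CO3, toluene, 80 °C) would close ring B to 13 with C2 untouched.

**Step 16.**
- What may go wrong: acid-promoted side reactions of the diene and of the allylic C2–O1 ether (cyclisation, solvent addition, ionisation with loss of configuration), and consumption of 22 by the one-carbon units released from the MOM groups, if C–C bond formation is slower than acetal cleavage.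
- Fallback: it separates deprotection from coupling, sets out from 18 and rejoins at 24.
  - 18 would be exposed only briefly to HCl in MeOH at 0 °C without 22, so that methanol captures the benzylic cation and 1-[(2R)-4,6-dihydroxy-7-(methoxymethyl)-2-(6-methylhepta-1,5-dien-2-yl)-2,3-dihydro-1-benzofuran-5-yl]ethan-1-one F9 is isolated.
  - F9 would then be heated with the sodium salt of 22 in dioxane at 80 °C. Loss of methanol from the ortho-hydroxybenzyl ether would give 23 without acid, and conjugate addition of the pyranone anion would give 24.

**Step 13.**
- What may go wrong: deprotonation at sites other than C5. These are the benzylic CH2 on C7, and C3–H, which would be followed by β-elimination of the C7a phenoxide and opening of ring B. The hindered aryllithium may also enolise the amide.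
- Fallback: it fixes the metalation site by a carbon–halogen bond, sets out from 16 and rejoins at 18.
  - Electrophilic iodination (NIS, MeCN, 0 °C) at the only free ring position would give (2R)-5-iodo-4,6-bis(methoxymethoxy)-7-[(methoxymethoxy)methyl]-2-(6-methylhepta-1,5-dien-2-yl)-2,3-dihydro-1-benzofuran F10.
  - Iodine–magnesium exchange (iPrMgCl·LiCl, THF, −20 °C), which is faster than any deprotonation, and acylation with N-methoxy-N-methylacetamide would give 18.

**Step 12.**
- What may go wrong: incomplete methylenation of the α-branched ketone, partial epimerisation at C2 if traces of base or Lewis acid enolise 15, and isomerisation of the new alkene by titanium residues.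
- Fallback: a two-stage Peterson olefination, which sets out from 15 and rejoins at 16.
  - Addition of Me3SiCH2MgCl in the presence of CeCl3 (THF, −78 °C), a weakly basic nucleophile, would give 2-[(2R)-4,6-bis(methoxymethoxy)-7-[(methoxymethoxy)methyl]-2,3-dihydro-1-benzofuran-2-yl]-6-methyl-1-(trimethylsilyl)hept-5-en-2-ol F11.
  - Syn-elimination with KH (THF, 0 °C → rt) would give 16.

## Further compounds

F1 | step 9 | 1-bromo-3,5-dimethoxybenzene | COc1cc(Br)cc(OC)c1
F2 | step 9 | 2-bromo-4,6-dimethoxybenzaldehyde | O=Cc1c(Br)cc(OC)cc1OC
F3 | step 9 | 2-bromo-3-iodo-4,6-dimethoxybenzaldehyde | O=Cc1c(Br)c(I)c(OC)cc1OC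
F4 | step 9 | 2-bromo-4,6-dihydroxy-3-iodobenzaldehyde | O=Cc1c(Br)c(I)c(O)cc1O
F5 | step 9 | 2-bromo-3-iodo-4,6-bis(methoxymethoxy)benzaldehyde | O=Cc1c(Br)c(I)c(OCOC)cc1OCOC
F6 | step 9 | [2-bromo-3-iodo-4,6-bis(methoxymethoxy)phenyl]methanol | OCc1c(Br)c(I)c(OCOC)cc1OCOC
F7 | step 9 | 3-bromo-2-iodo-1,5-bis(methoxymethoxy)-4-[(methoxymethoxy)methyl]benzene | COCOCc1c(Br)c(I)c(OCOC)cc1OCOC
F8 | step 9 | (2R,3S)-1-{2-bromo-4,6-bis(methoxymethoxy)-3-[(methoxymethoxy)methyl]phenyl}-7-methyl-3-{[tri(propan-2-yl)silyl]oxy}oct-6-en-2-ol | CC(C)=CCC[C@H](O[Si](C(C)C)(C(C)C)C(C)C)[C@H](O)Cc1c(Br)c(COCOC)c(OCOC)cc1OCOC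
F9 | step 16 | 1-[(2R)-4,6-dihydroxy-7-(methoxymethyl)-2-(6-methylhepta-1,5-dien-2-yl)-2,3-dihydro-1-benzofuran-5-yl]ethan-1-one | C=C(CCC=C(C)C)[C@H]1Cc2c(O)c(C(C)=O)c(O)c(COC)c2O1
F10 | step 13 | (2R)-5-iodo-4,6-bis(methoxymethoxy)-7-[(methoxymethoxy)methyl]-2-(6-methylhepta-1,5-dien-2-yl)-2,3-dihydro-1-benzofuran | C=C(CCC=C(C)C)[C@H]1Cc2c(OCOC)c(I)c(OCOC)c(COCOC)c2O1
F11 | step 12 | 2-[(2R)-4,6-bis(methoxymethoxy)-7-[(methoxymethoxy)methyl]-2,3-dihydro-1-benzofuran-2-yl]-6-methyl-1-(trimethylsilyl)hept-5-en-2-ol (both carbinol epimers) | CC(C)=CCCC(O)(C[Si](C)(C)C)[C@H]1Cc2c(OCOC)cc(OCOC)c(COCOC)c2O1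
A1 | alternative 1 | 3-[(3-acetyl-2,4,6-trihydroxyphenyl)methyl]-6-ethyl-4-hydroxy-5-methyl-2H-pyran-2-one | CC(=O)c1c(O)cc(O)c(Cc2c(O)c(C)c(CC)oc2=O)c1O
A2 | alternative 1 | 6-ethyl-4-hydroxy-3-{[4-hydroxy-2-oxo-6-(2-oxopropyl)-2H-pyran-3-yl]methyl}-5-methyl-2H-pyran-2-one | CCc1oc(=O)c(Cc2c(O)cc(CC(C)=O)oc2=O)c(O)c1C
A3 | alternative 2 | 1-[(2R)-5-acetyl-4,6-bis(methoxymethoxy)-2,3-dihydro-1-benzofuran-2-yl]-5-methylhex-4-en-1-one | CC(C)=CCCC(=O)[C@H]1Cc2c(OCOC)c(C(C)=O)c(OCOC)cc2O1
A4 | alternative 2 | 1-{4-hydroxy-2,6-bis(methoxymethoxy)-3-[(4-methylbenzenesulfonyl)methyl]phenyl}ethan-1-one | CC(=O)c1c(OCOC)cc(O)c(CS(=O)(=O)c2ccc(C)cc2)c1OCOC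
A5 | alternative 2 | 1-(dimethyl-λ4-sulfanylidene)-6-methylhept-5-en-2-one | CS(C)=CC(=O)CCC=C(C)C
A6 | alternative 3 | (2R)-5-acetyl-7-[(6-ethyl-4-hydroxy-5-methyl-2-oxo-2H-pyran-3-yl)methyl]-6-hydroxy-2-(6-methylhepta-1,5-dien-2-yl)-2,3-dihydro-1-benzofuran-4-yl acetate | C=C(CCC=C(C)C)[C@H]1Cc2c(OC(C)=O)c(C(C)=O)c(O)c(Cc3c(O)c(C)c(CC)oc3=O)c2O1
A7 | alternative 3 | (2R)-dihydrobenzofuran-fused 2-oxochromane-3-carbonyl chloride (lactone C6–O–CO–CH(COCl)–CH2–C7; C4 acetate; C5 acetyl; 2-(6-methylhepta-1,5-dien-2-yl)) | C=C(CCC=C(C)C)[C@H]1Cc2c(OC(C)=O)c(C(C)=O)c3OC(=O)C(C(Cl)=O)Cc3c2O1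
A8 | alternative 3 | trimethyl(pent-2-en-3-yloxy)silane | CC=C(CC)O[Si](C)(C)C
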